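The product D forms from L.J and J.Z and can fall back to them, so I asked first what end state it tends to, then how fast J.Z arrives.

| setting | larch | ash | cedar | alder |
|---|---|---|---|---|
| L | 0.010 M | 0.010 M | 0.010 M (fed, over 20.0 h) | 0.010 M |
| Z | 0.0105 M | 0.0105 M (fed, over 20.0 h) | 0.0105 M | 0.0105 M |
| J | 0.0400 M | 0.0400 M | 0.0400 M | 0.0400 M |
| remark | one stirred flow tank at steady state, fed with the mixture as stated, mean residence time 40 h | a stirred flask in which Z is dosed at a steady rate over 20.0 h without added volume, worked up at 40 h | all but L at the start; L goes in evenly over 20.0 h, the run ends at 40 h | everything together in a closed stirred flask, run for 40 h |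
| time |  | 40 h | 40 h | 40 h |

    Z ⇌ X (K1 = 3.5, k1 = 0.0010 s⁻¹)
    L.J + J.Z ⇌ D (K2 = 100 M⁻¹, k2 = 0.0025 M⁻¹ s⁻¹)
    J + Z → J.Z (k3 = 0.0038 M⁻¹ s⁻¹)
    L + J → L.J (k4 = 0.018 M⁻¹ s⁻¹)

* the set-up with the highest amount of L.J at the outlet or at the end, in percent of the L put in ("none" if the first two lie within 2 percentage points) (larch / ash / cedar / alder / none)
* amount of L.J at the outlet or at the end, in percent of the L put in, larch
* amount of L.J at the outlet or at the end, in percent of the L put in, ash
* amount of L.J at the outlet or at the end, in percent of the L put in, cedar
* amount of L.J at the outlet or at the end, in percent of the L put in, alder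

- the stated concentrations are those of everything mixed, before any reaction; amounts are the same in each set-up
- the feed brings no volume worth counting
- run time (ash): 40 h

I supposed L to stand as L.J or D and the charge of Z as J.Z or D, with the equilibrium

[D] = 100 M⁻¹ × [L.J] × [J.Z], which gives [D] = 3.96 mM and L.J = 60.4%.

I called this the end share: the percent of L standing as L.J at that equilibrium, once the charge of Z has passed on.

In alder the half-life of L by step 4 alone, at the charged concentrations, was 0.27 h, and the half-life of Z by the forward rate of step 1 alone was 0.19 h. I treated the supply of J.Z as pseudo-first-order, with J held at its charge less that of L, and with Z taken as 22.2% of Z+X, the share that the equilibrium of step 1 gives: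

supply time = (1 + 3.5) / (0.0038 M⁻¹ s⁻¹ × 0.0300 M) = 11.0 h

Both half-lives were far shorter than this supply time. Against the hold of 40 h, the mean residence time in larch, the ratio was 3.65. Putting the J.Z and D that this allows into the same equilibrium gave:

larch, a tank: 8.24 mM, so L.J = 67.0%

alder, a closed flask: 10.2 mM, so L.J = 61.2%

I reckoned neither ash nor cedar.

The forecast named larch, with 70.9% for larch, 65.6% for ash, 62.5% for cedar and 62.8% for alder, on the ground that “D relaxes towards equilibrium”. Its larch stood higher than mine, 70.9% against 67.0%.

The simulation gave 70.8% for larch, 66.3% for ash, 62.7% for cedar and 63.2% for alder, so larch came out highest. With the hold at 3.65 supply times, alder ended 2.8 percentage points above the end share and larch 10 points above it. Cedar, left until 400 h, read 60.4%, close to the end share of 60.4%.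

The numbers of this flask come from no measurement; the run is a simulation.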